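**Strategy.** Ring C of the flavanone is cut at O1–C8a and C4–C4a. On benzo ring B these neighbouring carbons carry the ring oxygen and the C4 ketone, and C4a has the C5 oxygen at its other side: the ortho oxygen/acyl pattern that a 3-alkoxyaryne accepts with predictable orientation. In one operation a fluoride-released aryne takes the alkoxide oxygen of an (S)-3-silyloxy-3-phenylpropanoate at C8a and its ester carbon at C4a, closing ring C while C2 stays untouched. The aryne precursor is a 2-silylaryl triflate carrying two MOM ethers and the C6 methyl, made from a symmetric phenol. Acid deprotection and a squaramide-catalysed C8 alkylation with the isobutylidene ring A dione finish the target.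

Key step: step 6

Remarks on the chemistry:
- The (S)-hydroxy ester and the methoxybenzoate are taken as purchasable in the form shown.
- Ring B is protected as methoxymethyl (MOM) ethers, not benzyl ethers. The phenyl C–H bonds of benzyl groups would compete in the sterically governed borylation of step 2, and acid removal of MOM spares the C2–O1 benzylic ether and the C4 ketone.
- The alcohol of the hydroxy ester is silylated before the key step, so that the flask holds no O–H proton.
- The descriptor (R) for the benzylic centre refers to the enol tautomer drawn for the target.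

**Step 1**
Reactants: 1 2-methylresorcinol
Product: 2 1,3-bis(methoxymethoxy)-2-methylbenzene
Conditions: MOMCl (2.4 equiv), i-Pr2NEt, CH2Cl2, 0 → 23 °C
Reagents that add atoms: chloromethyl methyl ether, COCCl
Why: Double O-alkylation of the phenols by the α-chloro ether (Williamson-type acetal formation) gives ethers that carry no aryl C–H bond and withstand base, organolithium and fluoride in the later steps.

**Step 2**
Reactants: 2 1,3-bis(methoxymethoxy)-2-methylbenzene
Product: 4 3,5-bis(methoxymethoxy)-4-methylphenol, via arylboronic pinacol ester 3 (not isolated)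
Conditions: [Ir(OMe)(cod)]2 (1.5 mol%), 4,4′-di-tert-butyl-2,2′-bipyridine (3 mol%), B2pin2 (1.0 equiv), THF, 80 °C; then 30% H2O2, NaOH (aq), 0 °C
Reagents that add atoms: hydrogen peroxide, OO
Why: Sterically governed iridium-catalysed C–H borylation goes to C5, the only ring C–H without an ortho substituent, and peroxide oxidation of the boronate (1,2-aryl shift from boron to oxygen) gives the symmetric phenol in a one-pot borylation–oxidation.

**Step 3**
Reactants: 4 3,5-bis(methoxymethoxy)-4-methylphenol
Product: 5 2-bromo-3,5-bis(methoxymethoxy)-4-methylphenol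
Conditions: N-bromosuccinimide (1.0 equiv), CH2Cl2, −78 → −30 °C
Reagents that add atoms: N-bromosuccinimide, O=C1CCC(=O)N1Br
Why: Electrophilic aromatic bromination can give one monobromide only, since C2 and C6 are equivalent by symmetry and the para position is blocked by the methyl group; one equivalent at low temperature should hold back the second bromination.

**Step 4**
Reactants: 5 2-bromo-3,5-bis(methoxymethoxy)-4-methylphenol
Product: 8 3,5-bis(methoxymethoxy)-4-methyl-2-(trimethylsilyl)phenyl trifluoromethanesulfonate, via aryl trimethylsilyl ether 6 (not isolated), via lithium 2-silylphenoxide 7 (not isolated)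
Conditions: (Me3Si)2NH, THF, 65 °C, then evaporation; n-BuLi, THF, −78 °C; Tf2O, −78 °C
Reagents that add atoms: hexamethyldisilazane, C[Si](C)(C)N[Si](C)(C)C; trifluoromethanesulfonic anhydride, O=S(=O)(OS(=O)(=O)C(F)(F)F)C(F)(F)F
Why: O-silylation, bromine–lithium exchange and 1,3 O→C silyl migration (retro-Brook rearrangement) put the silyl group between the phenoxide and the C3 ether, and triflation of the lithium phenoxide in the same flask follows the standard one-pot route to 2-silylaryl triflates; exchange at −78 °C is faster than any lithiation directed by the MOM groups.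

**Step 5**
Reactants: 9 methyl (S)-3-hydroxy-3-phenylpropanoate
Product: 10 methyl (S)-3-phenyl-3-(trimethylsilyloxy)propanoate
Conditions: Me3SiCl, Et3N, CH2Cl2, 0 °C
Reagents that add atoms: chlorotrimethylsilane, C[Si](C)(C)Cl
Why: O-silylation of the secondary alcohol with a silyl chloride and an amine base leaves the C–O bond at the stereocentre untouched, so the (S) configuration is kept and a proton-free alkoxide source results.

**Step 6**
Reactants: 8 3,5-bis(methoxymethoxy)-4-methyl-2-(trimethylsilyl)phenyl trifluoromethanesulfonate (1.0 equiv); 10 methyl (S)-3-phenyl-3-(trimethylsilyloxy)propanoate (1.3 equiv)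
Product: 13 (2S)-5,7-bis(methoxymethoxy)-6-methyl-2-phenylchroman-4-one, via aryne 11 (not isolated), via cesium alkoxide 12 (not isolated)
Conditions: CsF (1.1 equiv), 18-crown-6 (1.1 equiv), THF, 0 → 23 °C, closed vessel; then pH 7 buffer
Reagents that add atoms: none
Why: Proposed new method: fluoride attacks silicon in 8 and expels triflate to give aryne 11 and also unmasks 10 as alkoxide 12, which adds through oxygen to the aryne carbon remote from the C5 ether (O1–C8a) so that the aryl anion forms at C4a beside that inductively withdrawing oxygen; this anion attacks the methyl ester (C4–C4a) and expels methoxide, which is silylated by 10 or by Me3SiF, so that no base should remain once the fluoride is used up. The closest known reaction type is the CsF-mediated annulation of arynes with methyl salicylates to xanthones, where a phenoxide adds and the aryl anion then acylates on the ester; here the oxygen nucleophile is an aliphatic alkoxide. Ring C closes by 6-exo-trig acyl substitution of the aryl anion on the ester carbonyl. No stereocentre is made, and because the carbinol C–O bond is never broken C2 keeps the (S) configuration brought in by 9. The step needs regioselective addition to the unsymmetrical aryne, secured by the C5 alkoxy group as in 3-alkoxybenzynes, and acylation ahead of protonation, secured by the absence of any O–H or N–H bond in the flask (silyl ether in place of the alcohol, THF in place of acetonitrile). The place of the methyl group at C6 follows from the symmetric phenol 4 without any choice.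

**Step 7**
Reactants: 13 (2S)-5,7-bis(methoxymethoxy)-6-methyl-2-phenylchroman-4-one
Product: 14 (2S)-5,7-dihydroxy-6-methyl-2-phenylchroman-4-one
Conditions: HCl (1.25 M in MeOH), 40 °C
Reagents that add atoms: none
Why: Acid-catalysed acetal exchange with methanol removes both MOM groups, while the C4 ketone and the C2–O1 ether are inert to dilute acid and C2, which epimerises only through base-induced ring opening, should keep its configuration.

**Step 8**
Reactants: 15 methyl 2,6-dihydroxy-4-methoxybenzoate
Product: 16 methyl 2-hydroxy-4-methoxy-3,3,5-trimethyl-6-oxocyclohexa-1,4-diene-1-carboxylate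
Conditions: MeI (3.3 equiv), NaOMe (3.3 equiv), MeOH, 0 → 40 °C
Reagents that add atoms: iodomethane, CI
Why: Threefold C-methylation of the phenoxide (dearomatising alkylation, as used for syncarpic acid) is steered by the ester that blocks C1, so C3 and C5 are methylated, the third methyl breaks aromaticity, and the C4 methyl ether stops the sequence there because C5 cannot take a second methyl group.

**Step 9**
Reactants: 16 methyl 2-hydroxy-4-methoxy-3,3,5-trimethyl-6-oxocyclohexa-1,4-diene-1-carboxylate
Product: 18 3-hydroxy-5-methoxy-4,4,6-trimethylcyclohexa-2,5-dien-1-one, via carboxylic acid 17 (not isolated)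
Conditions: LiOH, THF/H2O, 50 °C; then 1 M HCl to pH 3, 0 → 23 °C
Reagents that add atoms: none
Why: Saponification of the ester and decarboxylation of the resulting vinylogous β-keto acid on acidification should free C2 of ring A, the enol ether being shielded from hydroxide by its place between a quaternary and a methyl-bearing carbon and by the charge of the enolate.

**Step 10**
Reactants: 18 3-hydroxy-5-methoxy-4,4,6-trimethylcyclohexa-2,5-dien-1-one; 19 isobutyraldehyde
Product: 21 5-methoxy-4,6,6-trimethyl-2-(2-methylpropylidene)cyclohex-4-ene-1,3-dione (E/Z mixture), via piperidine Mannich base 20 (not isolated)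
Conditions: piperidine (1.05 equiv), CH2Cl2, 0 → 23 °C; then 1 M HCl (aq), 0 °C; argon
Reagents that add atoms: none
Why: Knoevenagel condensation run by way of the piperidine Mannich base, from which cold acid removes the amine, keeps the acceptor masked until no free dione is left and so avoids the second Michael addition that leads to 2:1 adducts, as is done for syncarpic acid.

**Step 11**
Reactants: 14 (2S)-5,7-dihydroxy-6-methyl-2-phenylchroman-4-one; 21 5-methoxy-4,6,6-trimethyl-2-(2-methylpropylidene)cyclohex-4-ene-1,3-dione
Product: 22 2-[(1R)-1-[(2S)-5,7-dihydroxy-6-methyl-4-oxo-2-phenylchroman-8-yl]-2-methylpropyl]-3-hydroxy-5-methoxy-4,4,6-trimethylcyclohexa-2,5-dien-1-one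
Conditions: 3-{[3,5-bis(trifluoromethyl)phenyl]amino}-4-{[(8α,9S)-6′-methoxycinchonan-9-yl]amino}cyclobut-3-ene-1,2-dione (10 mol%), CH2Cl2/THF, −20 °C, argon
Reagents that add atoms: none
Why: In this enantioselective Friedel–Crafts-type Michael addition of an electron-rich phenol to an alkylidene 1,3-dione under bifunctional squaramide catalysis, the squaramide N–H bonds bind the dione carbonyls, the quinuclidine nitrogen holds the C7 hydroxyl, and C8, the only free position of ring B, attacks one face of the alkylidene carbon, so the (R) benzylic centre is set by the catalyst (the quinidine-derived pseudoenantiomer serves if the sense proves opposite), C2 is not touched, and tautomerisation restores the phenol and the ring A enol.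

**Compound list**
1 | 2-methylresorcinol | Cc1c(O)cccc1O | starting material
2 | 1,3-bis(methoxymethoxy)-2-methylbenzene | COCOc1cccc(OCOC)c1C | intermediate
3 | 2-[3,5-bis(methoxymethoxy)-4-methylphenyl]-4,4,5,5-tetramethyl-1,3,2-dioxaborolane | COCOc1cc(B2OC(C)(C)C(C)(C)O2)cc(OCOC)c1C | intermediate
4 | 3,5-bis(methoxymethoxy)-4-methylphenol | COCOc1cc(O)cc(OCOC)c1C | intermediate
5 | 2-bromo-3,5-bis(methoxymethoxy)-4-methylphenol | COCOc1cc(O)c(Br)c(OCOC)c1C | intermediate
6 | [2-bromo-3,5-bis(methoxymethoxy)-4-methylphenoxy]trimethylsilane | COCOc1cc(O[Si](C)(C)C)c(Br)c(OCOC)c1C | intermediate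
7 | lithium 3,5-bis(methoxymethoxy)-4-methyl-2-(trimethylsilyl)phenoxide | [Li+].COCOc1cc([O-])c([Si](C)(C)C)c(OCOC)c1C | intermediate
8 | 3,5-bis(methoxymethoxy)-4-methyl-2-(trimethylsilyl)phenyl trifluoromethanesulfonate | COCOc1cc(OS(=O)(=O)C(F)(F)F)c([Si](C)(C)C)c(OCOC)c1C | intermediate
9 | methyl (S)-3-hydroxy-3-phenylpropanoate | COC(=O)C[C@H](O)c1ccccc1 | starting material
10 | methyl (S)-3-phenyl-3-(trimethylsilyloxy)propanoate | COC(=O)C[C@H](O[Si](C)(C)C)c1ccccc1 | intermediate
11 | 3,5-bis(methoxymethoxy)-4-methylbenzyne (1,2-didehydrobenzene) | CC1=C(OCOC)C#CC=C1OCOC | intermediate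
12 | cesium (S)-3-methoxy-3-oxo-1-phenylpropan-1-olate | [Cs+].COC(=O)C[C@H]([O-])c1ccccc1 | intermediate
13 | (2S)-5,7-bis(methoxymethoxy)-6-methyl-2-phenylchroman-4-one | O=C1C[C@@H](c2ccccc2)Oc2cc(OCOC)c(C)c(OCOC)c21 | intermediate
14 | (2S)-5,7-dihydroxy-6-methyl-2-phenylchroman-4-one | O=C1C[C@@H](c2ccccc2)Oc2cc(O)c(C)c(O)c21 | intermediate
15 | methyl 2,6-dihydroxy-4-methoxybenzoate | COC(=O)c1c(O)cc(OC)cc1O | starting material
16 | methyl 2-hydroxy-4-methoxy-3,3,5-trimethyl-6-oxocyclohexa-1,4-diene-1-carboxylate | COC(=O)C1=C(O)C(C)(C)C(OC)=C(C)C1=O | intermediate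
17 | 2-hydroxy-4-methoxy-3,3,5-trimethyl-6-oxocyclohexa-1,4-diene-1-carboxylic acid | OC(=O)C1=C(O)C(C)(C)C(OC)=C(C)C1=O | intermediate
18 | 3-hydroxy-5-methoxy-4,4,6-trimethylcyclohexa-2,5-dien-1-one | COC1=C(C)C(=O)C=C(O)C1(C)C | intermediate
19 | isobutyraldehyde | CC(C)C=O | starting material
20 | 3-hydroxy-5-methoxy-4,4,6-trimethyl-2-[2-methyl-1-(piperidin-1-yl)propyl]cyclohexa-2,5-dien-1-one (racemic) | COC1=C(C)C(=O)C(C(N2CCCCC2)C(C)C)=C(O)C1(C)C | intermediate
21 | 5-methoxy-4,6,6-trimethyl-2-(2-methylpropylidene)cyclohex-4-ene-1,3-dione (E/Z mixture) | COC1=C(C)C(=O)C(=CC(C)C)C(=O)C1(C)C | intermediate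
22 | 2-[(1R)-1-[(2S)-5,7-dihydroxy-6-methyl-4-oxo-2-phenylchroman-8-yl]-2-methylpropyl]-3-hydroxy-5-methoxy-4,4,6-trimethylcyclohexa-2,5-dien-1-one | COC1=C(C)C(=O)C([C@@H](c2c(O)c(C)c(O)c3c2O[C@H](c2ccccc2)CC3=O)C(C)C)=C(O)C1(C)C | target

**Step count**
Total: 11 steps. Longest linear sequence: 7 steps (steps 1, 2, 3, 4, 6, 7, 11).

**Steps most likely to fail**

Step 6. The aryl anion may capture a proton before it acylates, the alkoxide may fragment by retro-aldol reaction, or ring C of the product may open under base with loss of configuration at C2. The fallback makes the same two bonds one after the other by known reactions and sets out from bromophenol 5. A Mitsunobu reaction with purchased methyl (R)-3-hydroxy-3-phenylpropanoate (COC(=O)C[C@@H](O)c1ccccc1; PPh3, DIAD, toluene, 0 °C) should give, with inversion at the carbinol carbon, methyl (S)-3-[2-bromo-3,5-bis(methoxymethoxy)-4-methylphenoxy]-3-phenylpropanoate F1. Bromine–lithium exchange (n-BuLi, THF, −100 °C) and attack of the aryllithium on the tethered ester (Parham cyclisation) then close ring C and return to the route at 13.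

Step 11. Facial selectivity at the alkylidene carbon may be poor, since the acceptor is a mixture of alkene isomers and the C2 centre is too remote to help, and the adduct may erode by retro-Michael reaction. The fallback relies on separation instead of catalyst control and sets out from 14 and 21. The addition is run with an achiral base (Et3N, 10 mol%, THF, 0 °C); because C2 is fixed, the two products are diastereomers, 22 and its benzylic epimer 2-[(1S)-1-[(2S)-5,7-dihydroxy-6-methyl-4-oxo-2-phenylchroman-8-yl]-2-methylpropyl]-3-hydroxy-5-methoxy-4,4,6-trimethylcyclohexa-2,5-dien-1-one F2. These are parted by preparative HPLC, and the route is rejoined at 22.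

Step 9. The enol ether may hydrolyse together with or in place of the ester, and saponification of the enolate may be slow. The fallback uses an ester that leaves under neutral conditions and sets out from 15.
- Saponification (NaOH, H2O/MeOH, 60 °C; cold acidification) gives 2,6-dihydroxy-4-methoxybenzoic acid F3.
- Carboxylate alkylation (allyl bromide, KHCO3, DMF, 23 °C) gives allyl 2,6-dihydroxy-4-methoxybenzoate F4.
- C-Trimethylation as in step 8, but in allyl alcohol (MeI, NaOCH2CH=CH2), gives allyl 2-hydroxy-4-methoxy-3,3,5-trimethyl-6-oxocyclohexa-1,4-diene-1-carboxylate F5.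
- Palladium-catalysed deallylation with formate and decarboxylation (Pd(OAc)2, PPh3, HCO2H, Et3N, THF, 23 °C) frees the acid without hydroxide or strong acid and returns to the route at 18.

**Further compounds**
F1 | step 6 | methyl (S)-3-[2-bromo-3,5-bis(methoxymethoxy)-4-methylphenoxy]-3-phenylpropanoate | COC(=O)C[C@H](Oc1cc(OCOC)c(C)c(OCOC)c1Br)c1ccccc1
F2 | step 11 | 2-[(1S)-1-[(2S)-5,7-dihydroxy-6-methyl-4-oxo-2-phenylchroman-8-yl]-2-methylpropyl]-3-hydroxy-5-methoxy-4,4,6-trimethylcyclohexa-2,5-dien-1-one | COC1=C(C)C(=O)C([C@H](c2c(O)c(C)c(O)c3c2O[C@H](c2ccccc2)CC3=O)C(C)C)=C(O)C1(C)C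
F3 | step 9 | 2,6-dihydroxy-4-methoxybenzoic acid | COc1cc(O)c(C(=O)O)c(O)c1
F4 | step 9 | allyl 2,6-dihydroxy-4-methoxybenzoate | C=CCOC(=O)c1c(O)cc(OC)cc1O
F5 | step 9 | allyl 2-hydroxy-4-methoxy-3,3,5-trimethyl-6-oxocyclohexa-1,4-diene-1-carboxylate | C=CCOC(=O)C1=C(O)C(C)(C)C(OC)=C(C)C1=O
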